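All runs stem from a simulated flask with made-up constants, and the scatter is random.

E takes one G and one L at each turn, so while we neglect Q, what is left of J and G together and what is left of L fall by equal steps.

| flask | J | L | remark | time |
|---|---|---|---|---|
| west | 0.037 M | 0.095 M | run made earlier |  |
| south-west | 0.12 M | 0.095 M | run made earlier |  |
| north-east | 0.10 M | 0.049 M | run made earlier |  |
| winter | 0.030 M | 0.0250 M |  | 6.0 h |
| noon | 0.10 M | 0.0950 M |  | 6.0 h |

- west (time / h: E / %): 1.50: 84.5; 3.00: 94.5; 5.00: 96.3; 6.00: 95.9
- south-west (time / h: E / %): 1.50: 45.8; 3.00: 65.9; 5.00: 68.0; 6.00: 68.7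
- north-east (time / h: E / %): 0.500: 7.3; 1.00: 22.3; 2.50: 42.8; 6.00: 49.9

(scatter of a reading: 1 percentage point)

- a species is counted by the J in it: one Q counts as two
- given per volume of solution although it is solid: J
- steps thought possible: G + L -> E; J <-> G; 2 J -> Q
- at the start none of J is in solution
- what has only dissolved of J counts as not reacted

- which of the two ends with the higher amount of E, in percent of the J charged ("neither" if they lie within 2 percentage points) (winter / noon / neither)
- E at the end, in percent of the J charged, winter
- E at the end, in percent of the J charged, noon

We watch winter in slow motion. It begins as solid J, and E lags: north-east reads 7.3% at 0.500 h and 22.3% at 1.00 h. Then G meets L, and we read the speed of that meeting from west, which is nearly pseudo-first-order. Between 1.50 h and 3.00 h, the gap to its plateau of 96.3% shrinks from 12 percentage points to 1.8 points. We replace L by its mean, 65.1% of its charge. L moves from 67.1% to 63.2%, so the mean costs little, but the scatter of 1 point makes the reading loose. It gives 20.3 M⁻¹ h⁻¹, our pair constant, the rate of E per unit of G and per unit of L.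

Winter charges L at 83.3% of J, so L is the limiting reagent and that fraction is the ceiling for E. With Q neglected, the surplus of J over L stays fixed, so the pair ratio, J and G left over L left, grows exponentially from 1.20. By 6.0 h we reckon it at 2.20. That leaves 16.6% of L and gives E 69.5%. We neglect Q here, since west, with more J, misses 3.7 points.

Noon's ceiling is 95.0%, but south-west misses 31 points. A power law through these two misses gives noon a loss of 22.5%, so we expect E 77.5%, ahead by 8 points.

The forecast says noon, with 57% for winter and 75% for noon, holding for winter that “dilute second-order consumption is slow”; our winter figure is higher.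

The flasks give noon: 70.5% in winter and 76.8% at noon.

    G + L → E (k = 0.00660 M⁻¹ s⁻¹)
    J ⇌ G, rate k2*(cs2 - [G]) while solid is left; crystals form when [G] > cs2 (solubility = 0.0620 M, k = 4.30 × 10⁻⁴ s⁻¹)
    2 J → Q (k = 0.00100 M⁻¹ s⁻¹)

Winter stands below the whole J charged at 6.00 h mainly because L is consumed as it works. The run with L held at its charge proves it: winter then gives 94.5% against 70.5%, and that gain is 81% of what is missing to the whole J charged. With 15% of L left, G has a half-life of 7.6 h by this step, longer than the whole run.

Take winter with 0.051 M of J. The pair constant gives a ceiling of 49.0%, a pair ratio of 48.1, 2.21% of L left and E 47.9%. That flask gives 47.8%, with 2.4% of L left.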